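The route rests on cutting the bond between the benzylic CH2 and C8 of the catechin A ring. The acylphloroglucinol ring bears free hydroxyls on both carbons next to its CH2-bearing carbon, so Mannich base 8 loses dimethylamine on warming to give o-quinone methide 10 with that CH2 as the exocyclic acceptor carbon. The phloroglucinol-type A ring of unprotected (+)-catechin, nucleophilic at C8 between ring oxygen O1 and the C7 hydroxyl, adds to it. One protecting-group-free operation joins the two halves and delivers the target; the purchased stereocentres (catechin C2 and C3, the (R)-2-methylbutanoyl carbon) are not touched.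

Key step: step 6

Remark: (R)-2-methylbutanoic acid (2) and (+)-catechin (9) are taken as purchasable single enantiomers and supply all three stereocentres; no stereocentre is created in the route.

Step 1
Reactants: 1 2-methylphloroglucinol (2-methylbenzene-1,3,5-triol); 2 (R)-2-methylbutanoic acid
Product: 4 (2R)-1-(2,4,6-trihydroxy-3-methylphenyl)-2-methylbutan-1-one, via acid chloride 3 (not isolated)
Conditions: 2, (COCl)2, cat. DMF, CH2Cl2, 0 °C to rt, concentrate; then 1, AlCl3 (4 equiv), CH2Cl2/PhNO2, 0 to 40 °C; aq HCl
Reagents that add atoms: none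
Why: Friedel–Crafts C-acylation of the very electron-rich ring by the acid chloride made without base (no ketene pathway); the two open ring positions of 1 are equivalent, the first acyl group deactivates the ring against a second, and the α-stereocentre of 2 should be carried through unchanged at this temperature.

Step 2
Reactants: 4 (2R)-1-(2,4,6-trihydroxy-3-methylphenyl)-2-methylbutan-1-one
Product: 5 (2R)-1-[2-hydroxy-4,6-bis(methoxymethoxy)-3-methylphenyl]-2-methylbutan-1-one
Conditions: MOMCl (2.1 equiv), i-Pr2NEt (3 equiv), CH2Cl2, 0 °C to rt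
Reagents that add atoms: chloromethyl methyl ether, COCCl
Why: Base-mediated O-alkylation (MOM ether formation) should take the two more acidic, less hindered phenols (O4 para to the ketone, O6 flanked by H), while the O2 hydroxyl, wedged between acyl and methyl and held in the C=O···H–O hydrogen bond, stays free.

Step 3
Reactants: 5 (2R)-1-[2-hydroxy-4,6-bis(methoxymethoxy)-3-methylphenyl]-2-methylbutan-1-one
Product: 6 (2R)-1-[2-methoxy-4,6-bis(methoxymethoxy)-3-methylphenyl]-2-methylbutan-1-one
Conditions: MeI (3 equiv), K2CO3, acetone, reflux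
Reagents that add atoms: iodomethane, CI
Why: Williamson O-methylation of the one remaining, chelated phenol; carbonate is too weak a base to enolise the hindered aryl ketone, so the α-stereocentre should survive.

Step 4
Reactants: 6 (2R)-1-[2-methoxy-4,6-bis(methoxymethoxy)-3-methylphenyl]-2-methylbutan-1-one
Product: 7 (2R)-1-(4,6-dihydroxy-2-methoxy-3-methylphenyl)-2-methylbutan-1-one
Conditions: HCl (1.25 M in MeOH), rt to 40 °C
Reagents that add atoms: none
Why: Acid-catalysed acetal cleavage (transacetalisation to dimethoxymethane) frees both phenols while the aryl methyl ether is inert; methanol traps the methoxymethyl cation so it should not alkylate the free ring carbon.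

Step 5
Reactants: 7 (2R)-1-(4,6-dihydroxy-2-methoxy-3-methylphenyl)-2-methylbutan-1-one
Product: 8 (2R)-1-{3-[(dimethylamino)methyl]-2,4-dihydroxy-6-methoxy-5-methylphenyl}-2-methylbutan-1-one
Conditions: CH2=NMe2+ I− (1.1 equiv), CH2Cl2, rt; then sat. aq NaHCO3
Reagents that add atoms: Eschenmoser's salt (N,N-dimethylmethyleneiminium iodide), C[N+](C)=C.[I-]
Why: Phenolic Mannich reaction with a preformed iminium salt at the only unsubstituted ring carbon, which lies between two hydroxyls; no free formaldehyde is present, so a methylene-bridged dimer should not form.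

Step 6
Reactants: 8 (2R)-1-{3-[(dimethylamino)methyl]-2,4-dihydroxy-6-methoxy-5-methylphenyl}-2-methylbutan-1-one; 9 (+)-catechin, (2R,3S)-2-(3,4-dihydroxyphenyl)-3,4-dihydro-2H-chromene-3,5,7-triol
Product: 11 (2R)-1-(3-{[(2R,3S)-2-(3,4-dihydroxyphenyl)-3,5,7-trihydroxy-3,4-dihydro-2H-chromen-8-yl]methyl}-2,4-dihydroxy-6-methoxy-5-methylphenyl)-2-methylbutan-1-one (target), via o-quinone methide 10 (not isolated)
Conditions: 9 (3 equiv), AcOH (2 equiv), degassed 1,4-dioxane, 80 °C, Ar; 8 added slowly
Reagents that add atoms: none
Why: Thermal 1,4-elimination of dimethylamine from the zwitterionic (phenoxide/ammonium) form of 8 gives o-quinone methide 10, an alkylidene-1,3-dicarbonyl-like acceptor; the A ring of 9 adds through C8 to its exocyclic CH2 (Michael/Friedel–Crafts) and both rings re-aromatise by tautomerisation. The closest known reaction type is the o-quinone methide route from Mannich bases to methylene-bridged acylphloroglucinols, together with the benzylation of flavan-3-ols by o-hydroxybenzyl electrophiles. No ring is closed and no stereocentre is formed; C2 and C3 of catechin and the side-chain centre are not involved, and the acetic acid buffer keeps the medium non-basic so that C2 should not epimerise. The step needs C-alkylation at C8 rather than C6 and mono- rather than bis-alkylation: C8 is flanked only by the 7-OH and by O1, which is tied back in the pyran ring, and is para to the 5-OH, whereas C6 sits between two solvated hydroxyls, so the fully substituted, bulky 10 should prefer C8, though this is a bias and not a guarantee. O-alkylation is reversible and should funnel to the C-adduct, and the threefold excess of 9 with slow addition of 8 should suppress the 6,8-bis-adduct and self-condensation of 8.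

Compound list
1 | 2-methylphloroglucinol (2-methylbenzene-1,3,5-triol) | Cc1c(O)cc(O)cc1O | starting material
2 | (R)-2-methylbutanoic acid | CC[C@@H](C)C(=O)O | starting material
3 | (2R)-2-methylbutanoyl chloride | CC[C@@H](C)C(=O)Cl | intermediate
4 | (2R)-1-(2,4,6-trihydroxy-3-methylphenyl)-2-methylbutan-1-one | CC[C@@H](C)C(=O)c1c(O)cc(O)c(C)c1O | intermediate
5 | (2R)-1-[2-hydroxy-4,6-bis(methoxymethoxy)-3-methylphenyl]-2-methylbutan-1-one | CC[C@@H](C)C(=O)c1c(OCOC)cc(OCOC)c(C)c1O | intermediate
6 | (2R)-1-[2-methoxy-4,6-bis(methoxymethoxy)-3-methylphenyl]-2-methylbutan-1-one | CC[C@@H](C)C(=O)c1c(OCOC)cc(OCOC)c(C)c1OC | intermediate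
7 | (2R)-1-(4,6-dihydroxy-2-methoxy-3-methylphenyl)-2-methylbutan-1-one | CC[C@@H](C)C(=O)c1c(O)cc(O)c(C)c1OC | intermediate
8 | (2R)-1-{3-[(dimethylamino)methyl]-2,4-dihydroxy-6-methoxy-5-methylphenyl}-2-methylbutan-1-one | CC[C@@H](C)C(=O)c1c(O)c(CN(C)C)c(O)c(C)c1OC | intermediate
9 | (+)-catechin, (2R,3S)-2-(3,4-dihydroxyphenyl)-3,4-dihydro-2H-chromene-3,5,7-triol | Oc1cc(O)c2c(c1)O[C@H](c1ccc(O)c(O)c1)[C@@H](O)C2 | starting material
10 | o-quinone methide, 5-hydroxy-3-methoxy-2-methyl-6-methylidene-4-[(2R)-2-methylbutanoyl]cyclohexa-2,4-dien-1-one | CC[C@@H](C)C(=O)C1=C(O)C(=C)C(=O)C(C)=C1OC | intermediate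
11 | (2R)-1-(3-{[(2R,3S)-2-(3,4-dihydroxyphenyl)-3,5,7-trihydroxy-3,4-dihydro-2H-chromen-8-yl]methyl}-2,4-dihydroxy-6-methoxy-5-methylphenyl)-2-methylbutan-1-one | CC[C@@H](C)C(=O)c1c(O)c(Cc2c(O)cc(O)c3c2O[C@H](c2ccc(O)c(O)c2)[C@@H](O)C3)c(O)c(C)c1OC | target

Total step count: 6. Longest linear sequence: 6 steps (1 and 2 to 4, then 5, 6, 7, 8 and 11).

Steps most likely to fail

Step 6. What may go wrong: poor discrimination between C6 and C8 of the unprotected A ring, a second benzylation of the product at C6, or self-condensation of the o-quinone methide. The fallback sets out from 8 and 9 and comes back at 11. Compound 9 is benzylated on its four phenols (BnBr, K2CO3, DMF) to 5,7,3',4'-tetra-O-benzyl-(+)-catechin F1, in which C6 is buried between two benzyloxy groups and electrophilic substitution is known to go to C8. Compound 8 is heated in methanol, where the o-quinone methide is trapped by solvent, to give the benzylic methyl ether (2R)-1-[2,4-dihydroxy-6-methoxy-3-(methoxymethyl)-5-methylphenyl]-2-methylbutan-1-one F2. F2 and F1 are joined by Lewis-acid Friedel–Crafts benzylation (BF3·OEt2, CH2Cl2, −20 °C) to the 8-benzylated tetra-O-benzyl ether F3. Hydrogenolysis (H2, Pd(OH)2/C, THF/MeOH) then removes the four benzyl groups without touching the chelated aryl ketone and returns 11.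

Step 2. What may go wrong: protection of the wrong ortho hydroxyl or formation of mixed bis-ethers, so that the later methyl group lands on the wrong oxygen. The fallback sets out from 4 and comes back at 7, bypassing 5 and 6; it differentiates the hydroxyls by steric exclusion instead of hydrogen bonding. TIPSCl and imidazole in DMF should silylate only O4 and O6, since the phenol between acyl and methyl is too hindered for a triisopropylsilyl group, giving the bis-TIPS ether F4. O-methylation (MeI, K2CO3, acetone) gives the methyl ether F5, and TBAF buffered with AcOH in THF removes both silyl groups to return 7.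

Step 1. What may go wrong: erosion of the α-stereocentre under AlCl3 by enolisation of the acid chloride or of the aluminium-chelated ketone, or diacylation. The fallback sets out from 1 and 2 and comes back at 4; it builds the ketone without acid by directed ortho-metalation. Compound 1 is converted (MOMCl, NaH, DMF) into 1,3,5-tris(methoxymethoxy)-2-methylbenzene F6, and 2 is coupled with MeNHOMe·HCl (EDC, Et3N, CH2Cl2) to the Weinreb amide (2R)-N-methoxy-N,2-dimethylbutanamide F7. Lithiation of F6 between two OMOM groups (n-BuLi, TMEDA, THF, 0 °C) and addition to F7 at −78 °C gives, through the stable chelated tetrahedral intermediate, the tris-MOM ketone F8. HCl in MeOH then frees triol 4.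

Further compounds
F1 | step 6 | 5,7,3',4'-tetra-O-benzyl-(+)-catechin | C(Oc1cc(OCc2ccccc2)c2c(c1)O[C@H](c1ccc(OCc3ccccc3)c(OCc3ccccc3)c1)[C@@H](O)C2)c1ccccc1
F2 | step 6 | (2R)-1-[2,4-dihydroxy-6-methoxy-3-(methoxymethyl)-5-methylphenyl]-2-methylbutan-1-one | CC[C@@H](C)C(=O)c1c(O)c(COC)c(O)c(C)c1OC
F3 | step 6 | 5,7,3',4'-tetra-O-benzyl ether of 11 | CC[C@@H](C)C(=O)c1c(O)c(Cc2c(OCc3ccccc3)cc(OCc3ccccc3)c3c2O[C@H](c2ccc(OCc4ccccc4)c(OCc4ccccc4)c2)[C@@H](O)C3)c(O)c(C)c1OC
F4 | step 2 | (2R)-1-{2-hydroxy-3-methyl-4,6-bis[(triisopropylsilyl)oxy]phenyl}-2-methylbutan-1-one | CC[C@@H](C)C(=O)c1c(O[Si](C(C)C)(C(C)C)C(C)C)cc(O[Si](C(C)C)(C(C)C)C(C)C)c(C)c1O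
F5 | step 2 | (2R)-1-{2-methoxy-3-methyl-4,6-bis[(triisopropylsilyl)oxy]phenyl}-2-methylbutan-1-one | CC[C@@H](C)C(=O)c1c(O[Si](C(C)C)(C(C)C)C(C)C)cc(O[Si](C(C)C)(C(C)C)C(C)C)c(C)c1OC
F6 | step 1 | 1,3,5-tris(methoxymethoxy)-2-methylbenzene | Cc1c(OCOC)cc(OCOC)cc1OCOC
F7 | step 1 | (2R)-N-methoxy-N,2-dimethylbutanamide | CC[C@@H](C)C(=O)N(C)OC
F8 | step 1 | (2R)-2-methyl-1-[3-methyl-2,4,6-tris(methoxymethoxy)phenyl]butan-1-one | CC[C@@H](C)C(=O)c1c(OCOC)cc(OCOC)c(C)c1OCOC
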